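**Plan**

- Retrosynthesis: the C2 methyl and the C3 aryl group are traced back to the carbonyl carbon and the fused arene of a coumarin (C2=C3 restored, aryl–O–C(=O) lactone). The cyclohexane is then cut at C4–C5 and C1–C6 in one operation into that coumarin and a para-quinone methide.
- Enabling feature (cyclohexane numbered C1 Et, C2 Me, C3 Ar, C4 Me, C5 Ar, C6 spiro; these locants are used throughout): C2/C3 are C3/C4 of a 6,7-dimethoxycoumarin. C4 (the CH2 of its 4-ethyl group) is therefore a vinylogous donor and C1 (the acetoxy carbon on coumarin C3) an allylic acceptor. C5/C6 are the exocyclic carbon and the para ring carbon of a 2,5-dimethoxy quinone methide, an acceptor–donor pair of matching polarity.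
- Forward: coumarin acetate 6 (steps 1–4) and the latent quinone methide 11 (steps 5–7) are made separately. Step 8 joins them and closes the cyclohexane ring; the spiro dienone ring arises from the phenol ring by dearomatisation. Steps 9–13 open the lactone and carry its carbonyl carbon down to the axial C2 methyl.
- Stereochemistry: C1, C4, C5 and C6 in step 8 (cinchona amine bound at C1, inversion at C1, half-chair closure); C3 by a suprafacial 1,5-hydrogen shift in step 12; C2 by hydrogenation of an exocyclic methylene from its open face in step 13.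

Key step: step 8

Assumption: the sense of induction of the cinchona catalyst in step 8 cannot be predicted with confidence; the pseudo-enantiomer that leads to 14 is assigned by a test reaction, and the catalyst-bound ammonium species of that step are turnover intermediates that carry no compound numbers.

**Route**

Step 1
Reactants: 1 3,4-dimethoxyphenol
Product: 2 1-(2-hydroxy-4,5-dimethoxyphenyl)propan-1-one
Conditions: EtCO2H, BF3·OEt2, 90 °C
Reagents that add atoms: propanoic acid, CCC(=O)O
Why: Nencki-type Friedel–Crafts acylation of an electron-rich phenol should place the acyl group ortho to OH and para to the 3-methoxy group, where the product is held as a boron chelate.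

Step 2
Reactants: 2 1-(2-hydroxy-4,5-dimethoxyphenyl)propan-1-one; 3 ethyl 3-oxopentanoate
Product: 4 4-ethyl-6,7-dimethoxy-3-propanoyl-2H-chromen-2-one
Conditions: 3 (2 equiv), xylene, 140 °C (−EtOH); then piperidine (cat.), 140 °C (−H2O)
Reagents that add atoms: none
Why: O-acylation of the phenol by the β-keto ester (acylketene transfer) followed by amine-catalysed intramolecular Knoevenagel condensation onto the aryl ketone is the usual way from 2-hydroxyaryl ketones to 3-acyl-4-alkylcoumarins.

Step 3
Reactants: 4 4-ethyl-6,7-dimethoxy-3-propanoyl-2H-chromen-2-one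
Product: 5 (±)-4-ethyl-3-(1-hydroxypropyl)-6,7-dimethoxy-2H-chromen-2-one
Conditions: NaBH4, CeCl3·7H2O, MeOH, −20 °C
Reagents that add atoms: none
Why: Luche 1,2-reduction of the ketone, with cerium suppressing conjugate reduction of the doubly activated C3=C4 bond and the lactone untouched; the carbinol is left racemic on purpose because step 8 erases this centre.

Step 4
Reactants: 5 (±)-4-ethyl-3-(1-hydroxypropyl)-6,7-dimethoxy-2H-chromen-2-one
Product: 6 (±)-1-(4-ethyl-6,7-dimethoxy-2-oxo-2H-chromen-3-yl)propyl acetate
Conditions: Ac2O, pyridine, DMAP (cat.), 0 °C → rt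
Reagents that add atoms: acetic anhydride, CC(=O)OC(C)=O
Why: DMAP-catalysed acylation of the secondary alcohol gives a Morita–Baylis–Hillman-type acetate; the weak amine base cannot remove the γ-hydrogen, so no elimination is expected.

Step 5
Reactants: 7 2,5-dimethoxyphenol
Product: 8 4-bromo-2,5-dimethoxyphenol
Conditions: NBS, MeCN, 0 °C
Reagents that add atoms: N-bromosuccinimide, O=C1CCC(=O)N1Br
Why: Electrophilic aromatic bromination should go para to the free hydroxyl, the most activated and least hindered position.

Step 6
Reactants: 8 4-bromo-2,5-dimethoxyphenol; 9 2,4,5-trimethoxybenzaldehyde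
Product: 10 (±)-(4-hydroxy-2,5-dimethoxyphenyl)(2,4,5-trimethoxyphenyl)methanol
Conditions: n-BuLi (2.2 equiv), THF, −78 → 0 °C; then 9, −78 °C → rt; aq NH4Cl
Reagents that add atoms: none
Why: O-deprotonation and bromine–lithium exchange (helped by the ortho methoxy group) give the lithiated phenoxide, which adds 1,2 to the aldehyde; the racemic carbinol centre becomes sp2 in step 8.

Step 7
Reactants: 10 (±)-(4-hydroxy-2,5-dimethoxyphenyl)(2,4,5-trimethoxyphenyl)methanol
Product: 11 (±)-2,5-dimethoxy-4-[(4-methylbenzenesulfonyl)(2,4,5-trimethoxyphenyl)methyl]phenol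
Conditions: p-TolSO2H, MgSO4, CH2Cl2, rt
Reagents that add atoms: p-toluenesulfinic acid, Cc1ccc(cc1)S(=O)O
Why: The doubly donor-substituted benzhydrol ionises under the mild acidity of the sulfinic acid and is captured at sulfur (SN1 sulfonylation), which should give a bench-stable latent quinone methide.

Step 8
Reactants: 6 (±)-1-(4-ethyl-6,7-dimethoxy-2-oxo-2H-chromen-3-yl)propyl acetate; 11 (±)-2,5-dimethoxy-4-[(4-methylbenzenesulfonyl)(2,4,5-trimethoxyphenyl)methyl]phenol
Product: 14 spirodienone lactone (2,3-didehydrotatanan B in its coumarin lactone form), via quinone methide 12 (not isolated), via dialkylidene lactone 13 (not isolated)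
Conditions: Cs2CO3 (2.5 equiv), (DHQ)2PHAL or (DHQD)2PHAL (20 mol %; the pseudo-enantiomer that gives the drawn configuration), MeCN, −20 °C → rt
Reagents that add atoms: none
Why: Proposed new method: carbonate turns 11 into quinone methide 12 (1,6-loss of sulfinate) and 6 into diene 13 (loss of acetate through the extended enolate, which cannot be avoided for this Morita–Baylis–Hillman-type acetate); the quinuclidine nitrogen of the catalyst adds reversibly to C1 of 13, the only site whose attack regenerates the extended lactone enolate, this C1-ammonium enolate adds through its ethylidene carbon to the exocyclic carbon of 12 (C4–C5), and the phenolate so formed displaces the ammonium at C1 with its para carbon (C1–C6) and frees the catalyst. The closest known reactions are Lewis-base-catalysed (3+2) annulations of Morita–Baylis–Hillman carbonates with para-quinone methides (1,6-addition of the onium-bound carbanion, dearomative ring closure with loss of the Lewis base) and vinylogous 1,6-additions of 4-alkylcoumarin dienolates; a vinylogous (4+2) version through a secondary onium centre is not known. The cyclohexane ring closes 6-exo-tet by SN2 at C1, which is at the same time the para C-alkylation that dearomatises the phenolate to the spiro dienone. C5 and C4 are set in the 1,6-addition, where the chiral ammonium on the neighbouring C1 selects the enolate face and an open antiperiplanar approach puts methyl and aryl anti; C1 arises by inversion at the ammonium-bearing carbon, whose epimers equilibrate through 13 before the C–C bond forms, in a half-chair that keeps ethyl pseudo-equatorial; C6 follows from the same half-chair, with the methoxy-bearing ring carbon equatorial and the CH arm axial. The step needs the stepwise onium pathway to outrun the direct [4+2] addition of free 13 to 12, which would be suprafacial on the diene and lead to the C1/C4-cis series; on the substrate side this is secured by the fully substituted C3=C4 bond of the coumarin, which blocks SN2′ and α-attack and leaves C1 and the ethylidene carbon as the only reactive sites, and by the far higher nucleophilicity of the ammonium enolate compared with the neutral diene.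

Step 9
Reactants: 14 spirodienone lactone
Product: 15 triol (allylic alcohol, phenol and dienol; dienol carbinol as an epimer mixture)
Conditions: DIBAL-H (6 equiv), CH2Cl2, −78 → 0 °C; Rochelle salt work-up at pH ≥ 7
Reagents that add atoms: none
Why: DIBAL 1,2-reduction of both carbonyl groups opens the aryl lactone to the (Z)-allylic alcohol and phenol and takes the dienone to the dienol, so the two carbonyls need not be told apart and the vinylogous acidity of C4–H is removed at once.

Step 10
Reactants: 15 triol
Product: 16 aryl methyl ether diol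
Conditions: MeI, K2CO3, acetone, rt
Reagents that add atoms: iodomethane, CI
Why: Williamson O-methylation in which carbonate deprotonates only the phenol, completing the 2,4,5-trimethoxyphenyl ring while the basic medium protects the acid-labile bis-enol ether dienol.

Step 11
Reactants: 16 aryl methyl ether diol
Product: 17 enal dienone
Conditions: MnO2 (excess), CH2Cl2, rt
Reagents that add atoms: none
Why: Neutral MnO2 oxidation of both allylic alcohols should restore the cross-conjugated dienone and give the tetrasubstituted enal without touching any stereocentre.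

Step 12
Reactants: 17 enal dienone
Product: 19 2-methylidene spirodienone (2-demethyl-2-methylidenetatanan B), via tosylhydrazone 18 (not isolated)
Conditions: TsNHNH2, THF, rt; then catecholborane, CHCl3, 0 °C; then NaOAc·3H2O, 60 °C
Reagents that add atoms: none
Why: Reductive 1,3-transposition of an enal tosylhydrazone (Kabalka reduction): 1,2-hydride addition, loss of sulfinate and retro-ene loss of N2 from the allylic diazene deliver hydrogen suprafacially to C3 and move the double bond to the exocyclic position; the hydrogen should arrive axially on the half-chair that keeps ethyl, methyl and the C5 aryl pseudo-equatorial, on the face away from the axial CH= arm of the spiro ring, so the C3 aryl ends equatorial and trans to the C4 methyl.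

Step 13
Reactants: 19 2-methylidene spirodienone
Product: 20 tatanan B
Conditions: H2 (3 atm), RhCl(PPh3)3 (10 mol %), benzene–EtOH, rt
Reagents that add atoms: none
Why: Wilkinson hydrogenation should reduce the 1,1-disubstituted exocyclic alkene and spare the hindered trisubstituted alkoxy-enone double bonds; hydrogen adds to C2 from the face bearing the axial C1–H and C3–H because the other face is covered by the syn-axial CH= arm of the spiro ring, which makes the new methyl axial and cis to the C1 ethyl and C3 aryl groups.

**Compound list**

1 | 3,4-dimethoxyphenol | COc1ccc(O)cc1OC | starting material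
2 | 1-(2-hydroxy-4,5-dimethoxyphenyl)propan-1-one | CCC(=O)c1cc(OC)c(OC)cc1O | intermediate
3 | ethyl 3-oxopentanoate | CCC(=O)CC(=O)OCC | starting material
4 | 4-ethyl-6,7-dimethoxy-3-propanoyl-2H-chromen-2-one | CCC(=O)c1c(CC)c2cc(OC)c(OC)cc2oc1=O | intermediate
5 | (±)-4-ethyl-3-(1-hydroxypropyl)-6,7-dimethoxy-2H-chromen-2-one | CCC(O)c1c(CC)c2cc(OC)c(OC)cc2oc1=O | intermediate
6 | (±)-1-(4-ethyl-6,7-dimethoxy-2-oxo-2H-chromen-3-yl)propyl acetate | CCC(OC(C)=O)c1c(CC)c2cc(OC)c(OC)cc2oc1=O | intermediate
7 | 2,5-dimethoxyphenol | COc1ccc(OC)c(O)c1 | starting material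
8 | 4-bromo-2,5-dimethoxyphenol | COc1cc(Br)c(OC)cc1O | intermediate
9 | 2,4,5-trimethoxybenzaldehyde | COc1cc(OC)c(C=O)cc1OC | starting material
10 | (±)-(4-hydroxy-2,5-dimethoxyphenyl)(2,4,5-trimethoxyphenyl)methanol | COc1cc(C(O)c2cc(OC)c(OC)cc2OC)c(OC)cc1O | intermediate
11 | (±)-2,5-dimethoxy-4-[(4-methylbenzenesulfonyl)(2,4,5-trimethoxyphenyl)methyl]phenol | COc1cc(C(c2cc(OC)c(OC)cc2OC)S(=O)(=O)c2ccc(C)cc2)c(OC)cc1O | intermediate
12 | (E)-2,5-dimethoxy-4-[(2,4,5-trimethoxyphenyl)methylidene]cyclohexa-2,5-dien-1-one, aryl syn to the ring CH (formed in situ) | O=C1C=C(OC)/C(=C/c2cc(OC)c(OC)cc2OC)C=C1OC | intermediate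
13 | (3Z,4E)-4-ethylidene-6,7-dimethoxy-3-propylidene-3,4-dihydro-2H-chromen-2-one, both alkyl groups pointing outward (formed in situ) | CC/C=C1\C(=O)Oc2cc(OC)c(OC)cc2/C1=C\C | intermediate
14 | spirodienone lactone: C2=C3 is the coumarin C3=C4 bond, C2 carries the lactone carbonyl, C3 the fused 6,7-dimethoxy arene; C1 ethyl and C5 aryl on one face, C4 methyl and the methoxy-bearing dienone carbon on the other (C1, C4, C5, C6 as in 20) | CC[C@@H]1C3=C(c4cc(OC)c(OC)cc4OC3=O)[C@@H](C)[C@H](c5cc(OC)c(OC)cc5OC)[C@]12C=C(OC)C(=O)C=C2OC | intermediate
15 | triol: C2 bears CH2OH, C3 bears 2-hydroxy-4,5-dimethoxyphenyl, spiro ring is the 2,5-dimethoxycyclohexa-2,5-dien-1-ol (carbinol epimers); C1, C4, C5, C6 as in 20 | CC[C@@H]1C(CO)=C(c3cc(OC)c(OC)cc3O)[C@@H](C)[C@H](c4cc(OC)c(OC)cc4OC)[C@]12C=C(OC)C(O)C=C2OC | intermediate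
16 | aryl methyl ether diol: as 15 with the C3 aryl group now 2,4,5-trimethoxyphenyl | CC[C@@H]1C(CO)=C(c3cc(OC)c(OC)cc3OC)[C@@H](C)[C@H](c4cc(OC)c(OC)cc4OC)[C@]12C=C(OC)C(O)C=C2OC | intermediate
17 | enal dienone: C2 bears CHO on the C2=C3 double bond, spiro dienone restored; C1, C4, C5, C6 as in 20 | CC[C@@H]1C(C=O)=C(c3cc(OC)c(OC)cc3OC)[C@@H](C)[C@H](c4cc(OC)c(OC)cc4OC)[C@]12C=C(OC)C(=O)C=C2OC | intermediate
18 | p-toluenesulfonylhydrazone of 17 (formed in situ) | CC[C@@H]1C(C=NNS(=O)(=O)c5ccc(C)cc5)=C(c3cc(OC)c(OC)cc3OC)[C@@H](C)[C@H](c4cc(OC)c(OC)cc4OC)[C@]12C=C(OC)C(=O)C=C2OC | intermediate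
19 | 2-methylidene spirodienone: exocyclic CH2 at C2, C3–H on the face opposite the C3 aryl; C1, C3, C4, C5, C6 as in 20 | CC[C@@H]1C(=C)[C@H](c3cc(OC)c(OC)cc3OC)[C@@H](C)[C@H](c4cc(OC)c(OC)cc4OC)[C@]12C=C(OC)C(=O)C=C2OC | intermediate
20 | tatanan B: C1 ethyl, C2 methyl, C3 aryl and C5 aryl on one face, C4 methyl and the methoxy-bearing spiro-ring carbon on the other (C1 R, C2 S, C3 S, C4 R, C5 R, C6 S in the numbering used here) | CC[C@@H]1[C@H](C)[C@H](c2cc(OC)c(OC)cc2OC)[C@@H](C)[C@H](c2cc(OC)c(OC)cc2OC)[C@]12C=C(OC)C(=O)C=C2OC | target

**Totals**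

Total step count: 13. Longest linear sequence: 10 steps (1–4, 8–13, from 3,4-dimethoxyphenol).

**Steps most likely to fail**

1. Step 8 (proposed new method). Free diene 13 may add to 12 in a direct concerted [4+2] without the catalyst, which would place ethyl and methyl cis and give no enantiocontrol. The bulky amine may fail to engage the secondary C1, the 1,6-addition may show poor anti selectivity, and carbonate may epimerise C4 of 14 through the lactone dienolate. Fallback with known reaction types, setting out from ketone 4 and sulfone 11 and returning at 14: the acidic vinylogous 1,3-dicarbonyl 4 is added 1,6 to 12 (released from 11 with aqueous K2CO3) under a bifunctional cinchona squaramide, an organocatalytic vinylogous 1,6-addition that sets C4 and C5 and gives the phenol ketone F1. The phenol is silylated (TBSCl, imidazole) to the silyl ether F2. The ketone is reduced under reagent control with (R)-Me-CBS and BH3·SMe2 to the (S)-carbinol F3. This is converted with Ms2O and Et3N at −40 °C into the mesylate F4, and TBAF then frees the phenolate, whose para carbon displaces the mesylate with inversion (alkylative dearomatisation) to give 14.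

2. Step 9. The bis-enol ether dienol may ionise on work-up or on silica (transposition to an enone or fragmentation at the spiro carbon), the hydroxymethyl phenol may close to a 2H-chromene, and reduction may stop at the lactol. Fallback that never reduces the dienone, setting out from 14 and returning at 17: the lactone is opened with aqueous NaOH in THF and the phenoxide methylated with Me2SO4 to the carboxylic acid F5 (at the price of exposing C4–H to base). The acid alone is reduced with BH3·SMe2 at 0 °C to the allylic alcohol F6, and MnO2 oxidation of F6 gives 17.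

3. Step 12. Hydrogen delivery to the fully substituted C3 may take place on the wrong face, or the hindered hydrazone may be reduced sluggishly so that the diazene decomposes without transposition. Fallback by metal-hydride delivery instead of a sigmatropic shift, setting out from 17 and returning at 19: the aldehyde is reduced selectively with NaBH4 at −78 °C to the allylic alcohol F6 (the compound already met under step 9), which is converted with ClCO2Me and pyridine into the allyl methyl carbonate F7. Tsuji formate reduction (Pd(OAc)2, PBu3, HCO2NH4, dioxane, 80 °C) then transfers hydride from palladium to the more substituted allyl terminus C3 and leaves the exocyclic alkene of 19.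

**Further compounds**

F1 | step 8 | 4-[1-(4-hydroxy-2,5-dimethoxyphenyl)-1-(2,4,5-trimethoxyphenyl)propan-2-yl]-6,7-dimethoxy-3-propanoyl-2H-chromen-2-one, both centres as C4 and C5 of 20 | CCC(=O)c1c([C@@H](C)[C@H](c2cc(OC)c(OC)cc2OC)c2cc(OC)c(O)cc2OC)c2cc(OC)c(OC)cc2oc1=O
F2 | step 8 | tert-butyldimethylsilyl ether of the phenol of F1 | CCC(=O)c1c([C@@H](C)[C@H](c2cc(OC)c(OC)cc2OC)c2cc(OC)c(O[Si](C)(C)C(C)(C)C)cc2OC)c2cc(OC)c(OC)cc2oc1=O
F3 | step 8 | 3-[(1S)-1-hydroxypropyl] carbinol from F2 | CC[C@H](O)c1c([C@@H](C)[C@H](c2cc(OC)c(OC)cc2OC)c2cc(OC)c(O[Si](C)(C)C(C)(C)C)cc2OC)c2cc(OC)c(OC)cc2oc1=O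
F4 | step 8 | methanesulfonate of F3 | CC[C@H](OS(C)(=O)=O)c1c([C@@H](C)[C@H](c2cc(OC)c(OC)cc2OC)c2cc(OC)c(O[Si](C)(C)C(C)(C)C)cc2OC)c2cc(OC)c(OC)cc2oc1=O
F5 | step 9 | ring-opened carboxylic acid: CO2H at C2, 2,4,5-trimethoxyphenyl at C3, dienone intact; C1, C4, C5, C6 as in 20 | CC[C@@H]1C(C(=O)O)=C(c3cc(OC)c(OC)cc3OC)[C@@H](C)[C@H](c4cc(OC)c(OC)cc4OC)[C@]12C=C(OC)C(=O)C=C2OC
F6 | step 9 | allylic alcohol: CH2OH at C2, dienone intact; C1, C4, C5, C6 as in 20 | CC[C@@H]1C(CO)=C(c3cc(OC)c(OC)cc3OC)[C@@H](C)[C@H](c4cc(OC)c(OC)cc4OC)[C@]12C=C(OC)C(=O)C=C2OC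
F7 | step 12 | methyl carbonate of F6 | CC[C@@H]1C(COC(=O)OC)=C(c3cc(OC)c(OC)cc3OC)[C@@H](C)[C@H](c4cc(OC)c(OC)cc4OC)[C@]12C=C(OC)C(=O)C=C2OC
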